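The route rests on redrawing the C7–C8 pair of the arylglycerol unit as a C7 aryl ketone on the guaiacyl ring (ring A) next to a C9 ester. C8, which carries the ether oxygen to the syringyl ring (ring B), then lies between two carbonyls and racemises freely. One asymmetric transfer hydrogenation with RuCl[(S,S)-TsDPEN](p-cymene) under dynamic kinetic resolution should turn this racemic α-aryloxy β-keto ester into a single threo hydroxy ester, fixing C8 for good and C7 provisionally. A Mitsunobu inversion at C7 then gives the erythro (7S,8R) series. The precursor is built from acetovanillone (glyceryl ether, Claisen carbon C9, bromination) and ethyl dihydrosinapate by phenoxide displacement.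

Key step: step 6

Remark: lignan numbering is used (C7 benzylic carbinol, C8 aryloxy carbon, C9 hydroxymethyl); the (S,S) hand of the catalyst is chosen from the usual aryl ketone model, and the (R,R) complex would be substituted, with nothing else changed, if the first run showed the opposite facial sense.

Step 1
Reactants: 1 acetovanillone; 2 1,3-bis(benzyloxy)propan-2-ol
Product: 3 1-[4-{[1,3-bis(benzyloxy)propan-2-yl]oxy}-3-methoxyphenyl]ethan-1-one
Conditions: PPh3, DIAD, THF, 0 °C to 40 °C
Reagents that add atoms: none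
Why: Mitsunobu etherification, in which the phenol (acidified by the para acetyl group) attacks the alkoxyphosphonium of the secondary alcohol; the carbinol carbon is not a stereocentre, so its inversion has no consequence.

Step 2
Reactants: 3 the aryl methyl ketone; 4 diethyl carbonate
Product: 5 ethyl 3-[4-{[1,3-bis(benzyloxy)propan-2-yl]oxy}-3-methoxyphenyl]-3-oxopropanoate
Conditions: NaH (2.5 equiv), 4 (excess), THF, reflux; then aq. HCl, 0 °C
Reagents that add atoms: none
Why: Crossed Claisen condensation of the methyl ketone enolate with the carbonate, pulled to completion by deprotonation of the β-keto ester product by NaH; the aryl and benzyl ethers are inert to the base.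

Step 3
Reactants: 5 the β-keto ester
Product: 6 ethyl 2-bromo-3-[4-{[1,3-bis(benzyloxy)propan-2-yl]oxy}-3-methoxyphenyl]-3-oxopropanoate (racemic)
Conditions: NBS (1.05 equiv), Mg(ClO4)2 (0.3 equiv), EtOAc, 0 °C to rt
Reagents that add atoms: N-bromosuccinimide (O=C1CCC(=O)N1Br)
Why: Electrophilic α-halogenation of the 1,3-dicarbonyl enol, whose formation Mg(ClO4)2 accelerates, should be much faster than bromination of the acyl-deactivated ring A or of the benzylic ether positions; the C–Br centre forms racemic, as intended.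

Step 4
Reactants: 7 sinapic acid
Product: 9 ethyl 3-(4-hydroxy-3,5-dimethoxyphenyl)propanoate, via dihydrosinapic acid 8 (not isolated)
Conditions: H2 (1 atm), 10% Pd/C, EtOH, rt; filter; then H2SO4 (cat.), reflux
Reagents that add atoms: ethanol (CCO)
Why: Heterogeneous catalytic hydrogenation of the cinnamic alkene followed by Fischer esterification in the same ethanol solution; the free phenol and the methyl ethers are untouched.

Step 5
Reactants: 6 the racemic α-bromo β-keto ester; 9 ethyl dihydrosinapate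
Product: 10 ethyl 3-[4-{[1,3-bis(benzyloxy)propan-2-yl]oxy}-3-methoxyphenyl]-2-[4-(3-ethoxy-3-oxopropyl)-2,6-dimethoxyphenoxy]-3-oxopropanoate (racemic at C8)
Conditions: K2CO3 (2 equiv), acetone, rt; aq. NH4Cl work-up
Reagents that add atoms: none
Why: Williamson-type SN2 displacement of the doubly activated secondary bromide by the phenoxide formed with K2CO3, which joins ring B to C8; the product is racemic at C8 and stays configurationally labile, which is what the next step needs.

Step 6
Reactants: 10 the racemic α-aryloxy β-keto ester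
Product: 11 ethyl (2S,3R)-3-[4-{[1,3-bis(benzyloxy)propan-2-yl]oxy}-3-methoxyphenyl]-2-[4-(3-ethoxy-3-oxopropyl)-2,6-dimethoxyphenoxy]-3-hydroxypropanoate (threo)
Conditions: RuCl[(S,S)-TsDPEN](p-cymene) (2 mol %), HCO2H/Et3N (5:2), CH2Cl2, 30 °C
Reagents that add atoms: none
Why: This is a Noyori–Ikariya asymmetric transfer hydrogenation under dynamic kinetic resolution, in which the Ru–H and the ligand N–H deliver hydride and proton to the C7 carbonyl through an outer-sphere six-membered transition state without chelation of the substrate, while C8 epimerises through the enol. The closest known reaction type is the transfer hydrogenation of racemic α-alkoxy β-keto esters with catalysts of the RuCl(TsDPEN)(arene) type in formic acid and triethylamine, which furnishes syn α-alkoxy β-hydroxy esters. No ring is closed. C7 is set by the catalyst (ring A lies under the η6-arene through a CH/π contact, so the (S,S) ligand should give 3R), and C8 is set by selection, because the catalyst-chosen C7 face is reached fastest in the C8 enantiomer that holds the C8–OAr bond anti to the incoming hydride (polar Felkin–Anh), which leads to the syn, that is threo, (2S,3R) ester. The step needs racemisation at C8 to outrun reduction and needs chemoselectivity for the ketone; the first is secured by the C8–H lying between ketone and ester and bearing an aryloxy group in an amine and formic acid medium, the second by the inertness of esters and benzyl ethers to this catalyst.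

Step 7
Reactants: 11 the threo (2S,3R) hydroxy ester
Product: 12 ethyl (2S,3S)-3-[4-{[1,3-bis(benzyloxy)propan-2-yl]oxy}-3-methoxyphenyl]-2-[4-(3-ethoxy-3-oxopropyl)-2,6-dimethoxyphenoxy]-3-[(4-nitrobenzoyl)oxy]propanoate (erythro)
Conditions: 4-nitrobenzoic acid, PPh3, DIAD, toluene, −20 °C to rt
Reagents that add atoms: 4-nitrobenzoic acid (O=C(O)c1ccc(cc1)[N+](=O)[O-])
Why: Mitsunobu esterification of the only free hydroxyl, in which 4-nitrobenzoate displaces the C7 alkoxyphosphonium by SN2 with inversion (threo to erythro, 3R to 3S); the ester and aryloxy group at C8 should hold back ionisation of the benzylic centre, and the acidic nucleophile keeps the medium too weakly basic for ready elimination.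

Step 8
Reactants: 12 the erythro 4-nitrobenzoate
Product: 13 (1S,2R)-1-[4-{[1,3-bis(benzyloxy)propan-2-yl]oxy}-3-methoxyphenyl]-2-[4-(3-hydroxypropyl)-2,6-dimethoxyphenoxy]propane-1,3-diol (erythro)
Conditions: LiBH4 (excess), THF, MeOH (2 equiv), 0 °C to rt; aq. NH4Cl
Reagents that add atoms: none
Why: Chemoselective ester reduction with LiBH4 takes both ethyl esters to primary alcohols and cleaves the 4-nitrobenzoate at its acyl carbon, so neither the C7–O nor the C8–O bond is broken and both stereocentres are retained.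

Step 9
Reactants: 13 the dibenzyl ether
Product: 14 (1S,2R)-1-{4-[(1,3-dihydroxypropan-2-yl)oxy]-3-methoxyphenyl}-2-[4-(3-hydroxypropyl)-2,6-dimethoxyphenoxy]propane-1,3-diol (target, erythro, 7S,8R)
Conditions: H2 (1 atm), 10% Pd/C, EtOAc/EtOH, rt
Reagents that add atoms: none
Why: Catalytic hydrogenolysis of the two alkyl benzyl ethers over Pd/C under neutral conditions, where the secondary benzylic C7–OH (whose hydrogenolysis needs acid), the aryl ethers and both stereocentres should be unaffected.

Compound list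
1 | acetovanillone (1-(4-hydroxy-3-methoxyphenyl)ethan-1-one) | CC(=O)c1ccc(O)c(OC)c1 | starting material
2 | 1,3-bis(benzyloxy)propan-2-ol | OC(COCc1ccccc1)COCc1ccccc1 | starting material
3 | 1-[4-{[1,3-bis(benzyloxy)propan-2-yl]oxy}-3-methoxyphenyl]ethan-1-one | CC(=O)c1ccc(OC(COCc2ccccc2)COCc2ccccc2)c(OC)c1 | intermediate
4 | diethyl carbonate | CCOC(=O)OCC | starting material
5 | ethyl 3-[4-{[1,3-bis(benzyloxy)propan-2-yl]oxy}-3-methoxyphenyl]-3-oxopropanoate | CCOC(=O)CC(=O)c1ccc(OC(COCc2ccccc2)COCc2ccccc2)c(OC)c1 | intermediate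
6 | ethyl 2-bromo-3-[4-{[1,3-bis(benzyloxy)propan-2-yl]oxy}-3-methoxyphenyl]-3-oxopropanoate (racemic) | CCOC(=O)C(Br)C(=O)c1ccc(OC(COCc2ccccc2)COCc2ccccc2)c(OC)c1 | intermediate
7 | sinapic acid ((E)-3-(4-hydroxy-3,5-dimethoxyphenyl)prop-2-enoic acid) | COc1cc(/C=C/C(=O)O)cc(OC)c1O | starting material
8 | dihydrosinapic acid (3-(4-hydroxy-3,5-dimethoxyphenyl)propanoic acid) | COc1cc(CCC(=O)O)cc(OC)c1O | intermediate
9 | ethyl dihydrosinapate (ethyl 3-(4-hydroxy-3,5-dimethoxyphenyl)propanoate) | CCOC(=O)CCc1cc(OC)c(O)c(OC)c1 | intermediate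
10 | ethyl 3-[4-{[1,3-bis(benzyloxy)propan-2-yl]oxy}-3-methoxyphenyl]-2-[4-(3-ethoxy-3-oxopropyl)-2,6-dimethoxyphenoxy]-3-oxopropanoate (racemic at C8) | COc1cc(C(=O)C(C(=O)OCC)Oc2c(OC)cc(CCC(=O)OCC)cc2OC)ccc1OC(COCc3ccccc3)COCc3ccccc3 | intermediate
11 | ethyl (2S,3R)-3-[4-{[1,3-bis(benzyloxy)propan-2-yl]oxy}-3-methoxyphenyl]-2-[4-(3-ethoxy-3-oxopropyl)-2,6-dimethoxyphenoxy]-3-hydroxypropanoate (threo) | COc1cc([C@@H](O)[C@@H](C(=O)OCC)Oc2c(OC)cc(CCC(=O)OCC)cc2OC)ccc1OC(COCc3ccccc3)COCc3ccccc3 | intermediate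
12 | ethyl (2S,3S)-3-[4-{[1,3-bis(benzyloxy)propan-2-yl]oxy}-3-methoxyphenyl]-2-[4-(3-ethoxy-3-oxopropyl)-2,6-dimethoxyphenoxy]-3-[(4-nitrobenzoyl)oxy]propanoate (erythro) | COc1cc([C@H](OC(=O)c3ccc(cc3)[N+](=O)[O-])[C@@H](C(=O)OCC)Oc2c(OC)cc(CCC(=O)OCC)cc2OC)ccc1OC(COCc4ccccc4)COCc4ccccc4 | intermediate
13 | (1S,2R)-1-[4-{[1,3-bis(benzyloxy)propan-2-yl]oxy}-3-methoxyphenyl]-2-[4-(3-hydroxypropyl)-2,6-dimethoxyphenoxy]propane-1,3-diol (erythro) | COc1cc([C@H](O)[C@@H](CO)Oc2c(OC)cc(CCCO)cc2OC)ccc1OC(COCc3ccccc3)COCc3ccccc3 | intermediate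
14 | (1S,2R)-1-{4-[(1,3-dihydroxypropan-2-yl)oxy]-3-methoxyphenyl}-2-[4-(3-hydroxypropyl)-2,6-dimethoxyphenoxy]propane-1,3-diol (CNP0324330.1) | COc1cc([C@H](O)[C@@H](CO)Oc2c(OC)cc(CCCO)cc2OC)ccc1OC(CO)CO | target

Total step count: 9. Longest linear sequence: 8 steps (steps 1, 2, 3, 5, 6, 7, 8 and 9 from acetovanillone); step 4 prepares the phenol partner in a side branch.

Steps most likely to fail

Step 6. Racemisation at C8 may fail to keep ahead of hydride transfer, or the bulky aryloxy group may weaken the syn preference or the facial control of the catalyst, so that several stereoisomers form together. The fallback is an auxiliary-controlled Evans syn aldol that sets out from 9 and 2 and comes back at 11. Vanillin F1 is etherified with 2 under Mitsunobu conditions (PPh3, DIAD, THF) to 4-{[1,3-bis(benzyloxy)propan-2-yl]oxy}-3-methoxybenzaldehyde F2. Phenol 9 is alkylated (K2CO3, NaI cat., MeCN, rt) with (S)-4-benzyl-3-(chloroacetyl)oxazolidin-2-one F3 to the aryloxyacetyl imide F4. The dibutylboron Z-enolate of F4 (Bu2BOTf, iPr2NEt, CH2Cl2, −78 °C to 0 °C) is then added to F2 and should give the syn aldol adduct F5 with the same (2S,3R) threo arrangement under control of the (S)-benzyl auxiliary. Ethanolysis with EtOMgBr in EtOH/THF at 0 °C removes the auxiliary and gives 11, after which steps 7 to 9 follow unchanged.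

Step 7. The C7 alkoxyphosphonium may eliminate across C7–C8 through the acidic C8–H, or the electron-rich benzylic carbon may partly ionise and erode the inversion. The fallback moves the inversion behind the reduction, onto a substrate whose C8–H is no longer acidic; it sets out from 11 and comes back at 13. Reduction of 11 with LiBH4 in THF gives the threo triol F6. Selective silylation of the two primary hydroxyls (TBSCl 2.1 equiv, imidazole, CH2Cl2, 0 °C) gives the bis-silyl ether F7. Mitsunobu reaction of its lone secondary hydroxyl (4-nitrobenzoic acid, PPh3, DIAD, toluene, −20 °C) should give the erythro 4-nitrobenzoate F8. Methanolysis (K2CO3, MeOH, rt) gives the erythro bis-silyl alcohol F9, and TBAF in THF then gives 13 for step 9.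

Step 5. Bromine may be transferred from the bromo keto ester to the phenoxide (reduction back to 5 in place of substitution), or the doubly ortho-substituted phenoxide may attack too slowly. The fallback forms the C8–O bond by carbenoid O–H insertion; it sets out from 5 and comes back at 10. Regitz diazo transfer to 5 (4-acetamidobenzenesulfonyl azide, Et3N, MeCN, rt) gives the diazo keto ester F10. Slow addition of F10 to phenol 9 with Rh2(OAc)4 (1 mol %) in toluene at 80 °C should give 10 directly, without passing through 6.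

Further compounds
F1 | step 6 | vanillin (bought) | O=Cc1ccc(O)c(OC)c1
F2 | step 6 | 4-{[1,3-bis(benzyloxy)propan-2-yl]oxy}-3-methoxybenzaldehyde | O=Cc1ccc(OC(COCc2ccccc2)COCc2ccccc2)c(OC)c1
F3 | step 6 | (S)-4-benzyl-3-(chloroacetyl)oxazolidin-2-one (bought, or made from (S)-4-benzyloxazolidin-2-one and chloroacetyl chloride) | O=C(CCl)N1[C@@H](Cc2ccccc2)COC1=O
F4 | step 6 | (S)-4-benzyl-3-{[4-(3-ethoxy-3-oxopropyl)-2,6-dimethoxyphenoxy]acetyl}oxazolidin-2-one | CCOC(=O)CCc1cc(OC)c(OCC(=O)N2[C@@H](Cc3ccccc3)COC2=O)c(OC)c1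
F5 | step 6 | (S)-4-benzyl-3-{(2S,3R)-3-[4-{[1,3-bis(benzyloxy)propan-2-yl]oxy}-3-methoxyphenyl]-2-[4-(3-ethoxy-3-oxopropyl)-2,6-dimethoxyphenoxy]-3-hydroxypropanoyl}oxazolidin-2-one | COc1cc([C@@H](O)[C@@H](C(=O)N4[C@@H](Cc5ccccc5)COC4=O)Oc2c(OC)cc(CCC(=O)OCC)cc2OC)ccc1OC(COCc3ccccc3)COCc3ccccc3
F6 | step 7 | (1R,2R)-1-[4-{[1,3-bis(benzyloxy)propan-2-yl]oxy}-3-methoxyphenyl]-2-[4-(3-hydroxypropyl)-2,6-dimethoxyphenoxy]propane-1,3-diol (threo triol) | COc1cc([C@@H](O)[C@@H](CO)Oc2c(OC)cc(CCCO)cc2OC)ccc1OC(COCc3ccccc3)COCc3ccccc3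
F7 | step 7 | (1R,2R)-1-[4-{[1,3-bis(benzyloxy)propan-2-yl]oxy}-3-methoxyphenyl]-3-[(tert-butyldimethylsilyl)oxy]-2-[4-{3-[(tert-butyldimethylsilyl)oxy]propyl}-2,6-dimethoxyphenoxy]propan-1-ol (threo) | COc1cc([C@@H](O)[C@@H](CO[Si](C)(C)C(C)(C)C)Oc2c(OC)cc(CCCO[Si](C)(C)C(C)(C)C)cc2OC)ccc1OC(COCc3ccccc3)COCc3ccccc3
F8 | step 7 | (1S,2R)-1-[4-{[1,3-bis(benzyloxy)propan-2-yl]oxy}-3-methoxyphenyl]-3-[(tert-butyldimethylsilyl)oxy]-2-[4-{3-[(tert-butyldimethylsilyl)oxy]propyl}-2,6-dimethoxyphenoxy]propyl 4-nitrobenzoate (erythro) | COc1cc([C@H](OC(=O)c3ccc(cc3)[N+](=O)[O-])[C@@H](CO[Si](C)(C)C(C)(C)C)Oc2c(OC)cc(CCCO[Si](C)(C)C(C)(C)C)cc2OC)ccc1OC(COCc4ccccc4)COCc4ccccc4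
F9 | step 7 | (1S,2R)-1-[4-{[1,3-bis(benzyloxy)propan-2-yl]oxy}-3-methoxyphenyl]-3-[(tert-butyldimethylsilyl)oxy]-2-[4-{3-[(tert-butyldimethylsilyl)oxy]propyl}-2,6-dimethoxyphenoxy]propan-1-ol (erythro) | COc1cc([C@H](O)[C@@H](CO[Si](C)(C)C(C)(C)C)Oc2c(OC)cc(CCCO[Si](C)(C)C(C)(C)C)cc2OC)ccc1OC(COCc3ccccc3)COCc3ccccc3
F10 | step 5 | ethyl 2-diazo-3-[4-{[1,3-bis(benzyloxy)propan-2-yl]oxy}-3-methoxyphenyl]-3-oxopropanoate | CCOC(=O)C(=[N+]=[N-])C(=O)c1ccc(OC(COCc2ccccc2)COCc2ccccc2)c(OC)c1
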